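**Plan**
1. Cuts: (a) the ester C–O bond at C3; (b) the C14–C15 single bond, giving a β-ring C18 trienyne (terminal alkyne C13≡C14, C20 methyl still absent) and an ε-ring C21 (E)-bromopentaene; (c) C10–C11, C10'–C11' and C14'–C15' in the same way, back to ring enynes; (d) the enynes to 3-silyloxy-β-ionone (cut at C6–C7 to the enol triflate of actinol) and 3-silyloxy-α-ionone.
2. Enabling feature: C13 carries the C20 methyl on an E-trisubstituted alkene whose other carbon, C14, bears only H and the bond to C15. This is exactly what syn-methylalumination of a terminal alkyne C13≡C14 gives, so the methyl branch, the E-C13=C14 geometry and the C14–C15 bond arise in one flask while two halves of similar size are joined (the same holds at C9, C9' and C13').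
3. Forward order: no ring is built (β-ring from actinol, ε-ring from α-ionone). Each chain grows outward from its ring by ketone-to-alkyne conversion, methylalumination/coupling with a C4 bromoenyne and, on the ε half, a C2 bromoiodoethene cap; then union, acylation of C3–OH and unmasking of C3'–OH.
4. Stereochemistry: C3 is bought with (4R,6R)-actinol; C6' is bought with (R)-α-ionone; C3' is set by enzymatic hydroxylation trans to the C6' side chain; all chain alkenes are E by syn-carbometalation, stereoretentive couplings, a Heck reaction and E-configured linkers.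
5. The two hydroxyls are told apart by carrying C3–OH free (as aluminium alkoxide) and C3'–OH as TBS ether through the union.

Key step: step 15

Assumption: (4R,6R)-actinol and (R)-(+)-α-ionone are taken as purchasable single enantiomers; all polyene intermediates are handled under argon with exclusion of light.

**Route**

Step 1
Reactants: 1 acetylene
Product: 2 (E)-1-bromo-2-iodoethene
Conditions: IBr, 48% aq. HBr, 0 °C
Reagents that add atoms: iodine monobromide, BrI
Why: Electrophilic halogenation of the alkyne through a bridged iodonium ion opened anti by bromide should give the E-1,2-dihaloethene.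

Step 2
Reactants: 2 (E)-1-bromo-2-iodoethene; 3 ethynyltrimethylsilane
Product: 5 (E)-(4-bromobut-3-en-1-yn-1-yl)trimethylsilane, via bromo[(trimethylsilyl)ethynyl]zinc 4 (not isolated)
Conditions: 3, n-BuLi, THF, −78 °C; ZnBr2, −78 → 0 °C; then 2 (1.3 equiv), Pd(PPh3)4 (2 mol %), 0 → 23 °C
Reagents that add atoms: none
Why: Negishi alkynylation in which zerovalent palladium inserts into the C–I bond far faster than into C–Br, so that a single coupling with retention of the E geometry is expected.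

Step 3
Reactants: 6 (4R,6R)-4-hydroxy-2,2,6-trimethylcyclohexan-1-one (actinol)
Product: 7 (4R,6R)-4-[(tert-butyldimethylsilyl)oxy]-2,2,6-trimethylcyclohexan-1-one
Conditions: TBSCl, imidazole, DMF, 23 °C
Reagents that add atoms: tert-butyldimethylsilyl chloride, CC(C)(C)[Si](C)(C)Cl
Why: Standard silylation of a secondary alcohol, which leaves both stereocentres untouched.

Step 4
Reactants: 7 (4R,6R)-4-[(tert-butyldimethylsilyl)oxy]-2,2,6-trimethylcyclohexan-1-one
Product: 8 (R)-4-[(tert-butyldimethylsilyl)oxy]-2,6,6-trimethylcyclohex-1-en-1-yl trifluoromethanesulfonate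
Conditions: LDA, THF, −78 → 0 °C; PhNTf2, −78 → 23 °C
Reagents that add atoms: N-phenylbis(trifluoromethanesulfonimide), O=S(=O)(N(c1ccccc1)S(=O)(=O)C(F)(F)F)C(F)(F)F
Why: Deprotonation at C6, the only enolisable position (C2 is quaternary), and O-sulfonylation (enol triflate formation) should give one tetrasubstituted enol triflate; the C6 stereocentre is erased by design and C4 is untouched.

Step 5
Reactants: 8 (R)-4-[(tert-butyldimethylsilyl)oxy]-2,6,6-trimethylcyclohex-1-en-1-yl trifluoromethanesulfonate; 9 but-3-en-2-one (methyl vinyl ketone)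
Product: 10 (E)-4-[(R)-4-[(tert-butyldimethylsilyl)oxy]-2,6,6-trimethylcyclohex-1-en-1-yl]but-3-en-2-one [(3R)-3-silyloxy-β-ionone]
Conditions: Pd(OAc)2 (5 mol %), PPh3 (10 mol %), Et3N, 9 (3 equiv), DMF, 65 °C
Reagents that add atoms: none
Why: Mizoroki–Heck vinylation of the enol triflate, in which syn-carbopalladation of the enone and syn-β-hydride elimination should give the E-dienone, that is the C6–C7 bond and the E-C7=C8 alkene.

Step 6
Reactants: 10 (3R)-3-silyloxy-β-ionone
Product: 12 {[(R)-4-[(E)-but-1-en-3-yn-1-yl]-3,5,5-trimethylcyclohex-3-en-1-yl]oxy}(tert-butyl)dimethylsilane, via diethyl dienyl phosphate 11 (not isolated)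
Conditions: LDA (1.05 equiv), THF, −78 °C; ClP(O)(OEt)2, −78 → 23 °C; LDA (2.3 equiv), −78 → 23 °C; then H2O
Reagents that add atoms: none
Why: Kinetic enolisation of the methyl ketone at C10, O-phosphorylation and base-induced elimination of diethyl phosphate from the enol phosphate (ketone-to-alkyne conversion) should give the terminal enyne with the E-C7=C8 alkene and the silyl ether intact.

Step 7
Reactants: 12 β-ring enyne; 5 (E)-(4-bromobut-3-en-1-yn-1-yl)trimethylsilane
Product: 14 tert-butyldimethyl{[(R)-3,5,5-trimethyl-4-[(1E,3E,5E)-3-methyl-8-(trimethylsilyl)octa-1,3,5-trien-7-yn-1-yl]cyclohex-3-en-1-yl]oxy}silane, via β-ring dienyldimethylalane 13 (not isolated)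
Conditions: Me3Al (2 equiv), Cp2ZrCl2 (25 mol %), ClCH2CH2Cl, 23 °C; volatiles removed; then 5, ZnCl2 (co-catalyst), Pd2(dba)3 (2.5 mol %), tri(2-furyl)phosphine (10 mol %), THF/DMF, 23 °C, dark
Reagents that add atoms: trimethylaluminium, C[Al](C)C
Why: Cp2ZrCl2-catalysed syn-methylalumination of the terminal alkyne (methyl to C9, aluminium to C10) followed by zinc-assisted Negishi coupling of the alkenylalane with the bromoenyne should set E-C9=C10 by the cis addition and keep E-C11=C12 by retention.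

Step 8
Reactants: 14 β-ring silylated trienyne
Product: 15 (R)-3,5,5-trimethyl-4-[(1E,3E,5E)-3-methylocta-1,3,5-trien-7-yn-1-yl]cyclohex-3-en-1-ol
Conditions: TBAF (3 equiv), THF, 0 → 23 °C
Reagents that add atoms: none
Why: Fluoride-induced desilylation should cleave both the alkynyl C–Si bond and the secondary silyl ether, freeing the terminal alkyne and the C3 hydroxyl in one operation without touching the triene.

Step 9
Reactants: 16 (R)-α-ionone [(E)-4-[(R)-2,6,6-trimethylcyclohex-2-en-1-yl]but-3-en-2-one]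
Product: 17 (E)-4-[(1R,4R)-4-hydroxy-2,6,6-trimethylcyclohex-2-en-1-yl]but-3-en-2-one [(3R,6R)-3-hydroxy-α-ionone]
Conditions: engineered cytochrome P450 BM3 variant (trans-3-selective), NADP+ (cat.), glucose dehydrogenase, D-glucose, O2 (air), potassium phosphate buffer pH 7.5, 2% DMSO, 25 °C
Reagents that add atoms: dioxygen, O=O
Why: Enzymatic allylic C–H hydroxylation (monooxygenation by hydrogen abstraction and oxygen rebound) at the unhindered allylic methylene C3, with the enzyme pocket delivering oxygen to the ring face opposite the C6 side chain, should set C3 as R (3,6-trans) while C6 is untouched.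

Step 10
Reactants: 17 (3R,6R)-3-hydroxy-α-ionone
Product: 18 (E)-4-[(1R,4R)-4-[(tert-butyldimethylsilyl)oxy]-2,6,6-trimethylcyclohex-2-en-1-yl]but-3-en-2-one
Conditions: TBSCl, imidazole, DMF, 23 °C
Reagents that add atoms: tert-butyldimethylsilyl chloride, CC(C)(C)[Si](C)(C)Cl
Why: Standard silylation of the allylic secondary alcohol under non-acidic conditions, which leaves both ring stereocentres untouched.

Step 11
Reactants: 18 (3R,6R)-3-silyloxy-α-ionone
Product: 20 tert-butyl{[(1R,4R)-4-[(E)-but-1-en-3-yn-1-yl]-3,5,5-trimethylcyclohex-2-en-1-yl]oxy}dimethylsilane, via ε-ring diethyl dienyl phosphate 19 (not isolated)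
Conditions: LDA (1.05 equiv), THF, −78 °C; ClP(O)(OEt)2, −78 → 23 °C; LDA (2.3 equiv), −78 → 23 °C; then H2O
Reagents that add atoms: none
Why: LDA at −78 °C should remove a proton of the methyl ketone in preference to the hindered, doubly allylic C6'–H, so that phosphorylation and elimination of the enol phosphate (ketone-to-alkyne conversion) give the terminal enyne without epimerisation at C6'.

Step 12
Reactants: 20 ε-ring enyne; 5 (E)-(4-bromobut-3-en-1-yn-1-yl)trimethylsilane
Product: 22 tert-butyldimethyl{[(1R,4R)-3,5,5-trimethyl-4-[(1E,3E,5E)-3-methyl-8-(trimethylsilyl)octa-1,3,5-trien-7-yn-1-yl]cyclohex-2-en-1-yl]oxy}silane, via ε-ring dienyldimethylalane 21 (not isolated)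
Conditions: Me3Al (2 equiv), Cp2ZrCl2 (25 mol %), ClCH2CH2Cl, 23 °C; volatiles removed; then 5, ZnCl2 (co-catalyst), Pd2(dba)3 (2.5 mol %), tri(2-furyl)phosphine (10 mol %), THF/DMF, 23 °C, dark
Reagents that add atoms: trimethylaluminium, C[Al](C)C
Why: Syn-methylalumination (methyl to C9', aluminium to C10') and Negishi coupling with the bromoenyne should set E-C9'=C10' and keep E-C11'=C12', the ring alkene and the allylic silyl ether being inert to the alane.

Step 13
Reactants: 22 ε-ring silylated trienyne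
Product: 23 tert-butyldimethyl{[(1R,4R)-3,5,5-trimethyl-4-[(1E,3E,5E)-3-methylocta-1,3,5-trien-7-yn-1-yl]cyclohex-2-en-1-yl]oxy}silane
Conditions: K2CO3 (cat.), MeOH/THF, 23 °C
Reagents that add atoms: none
Why: Methanolysis of the alkynyl C–Si bond (protodesilylation) should free the terminal alkyne while the secondary TBS ether survives the mild base.

Step 14
Reactants: 23 ε-ring trienyne; 2 (E)-1-bromo-2-iodoethene
Product: 25 {[(1R,4R)-4-[(1E,3E,5E,7E,9E)-10-bromo-3,7-dimethyldeca-1,3,5,7,9-pentaen-1-yl]-3,5,5-trimethylcyclohex-2-en-1-yl]oxy}(tert-butyl)dimethylsilane, via ε-ring tetraenyldimethylalane 24 (not isolated)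
Conditions: Me3Al (2 equiv), Cp2ZrCl2 (25 mol %), ClCH2CH2Cl, 23 °C; volatiles removed; then 2 (3 equiv), ZnCl2 (co-catalyst), Pd2(dba)3 (2.5 mol %), tri(2-furyl)phosphine (10 mol %), THF/DMF, 0 → 23 °C, dark
Reagents that add atoms: trimethylaluminium, C[Al](C)C
Why: Syn-methylalumination (methyl to C13', aluminium to C14') and Negishi coupling with excess bromoiodoethene, which should react at the C–I bond only, should give the E,E-bromodiene terminus with the bromide kept for the union.

Step 15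
Reactants: 15 β-ring C18 trienynol; 25 ε-ring C21 bromopentaene
Product: 27 (3R,3'R,6'R)-3'-[(tert-butyldimethylsilyl)oxy]-β,ε-caroten-3-ol (3'-O-TBS-lutein), via C14-alanyl aluminium alkoxide 26 (not isolated)
Conditions: 15 (1.3 equiv), Me3Al (3.5 equiv), Cp2ZrCl2 (25 mol %), ClCH2CH2Cl, 23 °C; volatiles removed; then 25 (1.0 equiv), ZnCl2 (co-catalyst), Pd2(dba)3 (2.5 mol %), tri(2-furyl)phosphine (10 mol %), THF/DMF, 23 °C, dark; aq. NaHCO3
Reagents that add atoms: trimethylaluminium, C[Al](C)C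
Why: Cp2ZrCl2-catalysed syn-methylalumination of the terminal alkyne of 15 places the methyl on C13 and aluminium on C14, giving the (E)-2-methylalkenylalane 26; ZnCl2 relays the alkenyl group to palladium, which has inserted into the C15–Br bond of 25 with retention, and reductive elimination forms the C14–C15 bond. The closest known reaction type is the one-pot zirconium-catalysed carboalumination/palladium- and zinc-co-catalysed Negishi coupling of conjugated enynes with alkenyl halides used in polyene assembly. No ring is closed and no stereocentre is created; the only new stereo element is the E-C13=C14 double bond, fixed by the cis addition, while the other alkene geometries and the stereocentres C3, C3' and C6' are carried through unchanged. The step needs methyl delivery to the internal alkyne carbon and reaction of the alkyne only, which the terminal position of the alkyne and the inertness of the ring and chain alkenes should secure. The free C3 hydroxyl is masked in the flask as its dimethylaluminium alkoxide, so that it emerges unprotected and distinct from the silylated C3' hydroxyl.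

Step 16
Reactants: 27 3'-O-TBS-lutein; 28 hexadecanoyl chloride (palmitoyl chloride)
Product: 29 (3R,3'R,6'R)-3'-[(tert-butyldimethylsilyl)oxy]-β,ε-caroten-3-yl hexadecanoate
Conditions: 28 (1.5 equiv), pyridine, DMAP (cat.), CH2Cl2, 0 → 23 °C, dark
Reagents that add atoms: none
Why: Esterification of the only free hydroxyl (C3–OH) with the acid chloride under nucleophilic catalysis should give the palmitate, site selectivity being secured by the silyl ether on the C3' oxygen.

Step 17
Reactants: 29 3'-O-TBS-lutein 3-palmitate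
Product: 30 (3R,3'R,6'R)-3'-hydroxy-β,ε-caroten-3-yl hexadecanoate (lutein 3-O-palmitate, target)
Conditions: TBAF, AcOH (1:1), THF, 0 → 23 °C, dark
Reagents that add atoms: none
Why: Fluoride desilylation buffered with acetic acid should unmask the allylic C3' hydroxyl without ionising the allylic C–O bond (no epimerisation or dehydration) and without cleaving the ester.

**Compound list**
1 | acetylene | C#C | starting material
2 | (E)-1-bromo-2-iodoethene | Br/C=C/I | intermediate
3 | ethynyltrimethylsilane | C#C[Si](C)(C)C | starting material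
4 | bromo[(trimethylsilyl)ethynyl]zinc | C[Si](C)(C)C#C[Zn]Br | intermediate
5 | (E)-(4-bromobut-3-en-1-yn-1-yl)trimethylsilane | C[Si](C)(C)C#C/C=C/Br | intermediate
6 | (4R,6R)-4-hydroxy-2,2,6-trimethylcyclohexan-1-one (actinol) | C[C@@H]1C[C@@H](O)CC(C)(C)C1=O | starting material
7 | (4R,6R)-4-[(tert-butyldimethylsilyl)oxy]-2,2,6-trimethylcyclohexan-1-one | C[C@@H]1C[C@@H](O[Si](C)(C)C(C)(C)C)CC(C)(C)C1=O | intermediate
8 | (R)-4-[(tert-butyldimethylsilyl)oxy]-2,6,6-trimethylcyclohex-1-en-1-yl trifluoromethanesulfonate | CC(C)(C)[Si](C)(C)O[C@@H]1CC(C)=C(OS(=O)(=O)C(F)(F)F)C(C)(C)C1 | intermediate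
9 | but-3-en-2-one | CC(=O)C=C | starting material
10 | (E)-4-[(R)-4-[(tert-butyldimethylsilyl)oxy]-2,6,6-trimethylcyclohex-1-en-1-yl]but-3-en-2-one | CC(C)(C)[Si](C)(C)O[C@@H]1CC(C)=C(/C=C/C(C)=O)C(C)(C)C1 | intermediate
11 | diethyl (E)-4-[(R)-4-[(tert-butyldimethylsilyl)oxy]-2,6,6-trimethylcyclohex-1-en-1-yl]buta-1,3-dien-2-yl phosphate | CC(C)(C)[Si](C)(C)O[C@@H]1CC(C)=C(/C=C/C(=C)OP(=O)(OCC)OCC)C(C)(C)C1 | intermediate
12 | {[(R)-4-[(E)-but-1-en-3-yn-1-yl]-3,5,5-trimethylcyclohex-3-en-1-yl]oxy}(tert-butyl)dimethylsilane | CC(C)(C)[Si](C)(C)O[C@@H]1CC(C)=C(/C=C/C#C)C(C)(C)C1 | intermediate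
13 | [(1E,3E)-4-[(R)-4-[(tert-butyldimethylsilyl)oxy]-2,6,6-trimethylcyclohex-1-en-1-yl]-2-methylbuta-1,3-dien-1-yl]dimethylalane | CC(C)(C)[Si](C)(C)O[C@@H]1CC(C)=C(/C=C/C(C)=C/[Al](C)C)C(C)(C)C1 | intermediate
14 | tert-butyldimethyl{[(R)-3,5,5-trimethyl-4-[(1E,3E,5E)-3-methyl-8-(trimethylsilyl)octa-1,3,5-trien-7-yn-1-yl]cyclohex-3-en-1-yl]oxy}silane | CC(C)(C)[Si](C)(C)O[C@@H]1CC(C)=C(/C=C/C(C)=C/C=C/C#C[Si](C)(C)C)C(C)(C)C1 | intermediate
15 | (R)-3,5,5-trimethyl-4-[(1E,3E,5E)-3-methylocta-1,3,5-trien-7-yn-1-yl]cyclohex-3-en-1-ol | O[C@@H]1CC(C)=C(/C=C/C(C)=C/C=C/C#C)C(C)(C)C1 | intermediate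
16 | (R)-α-ionone, (E)-4-[(R)-2,6,6-trimethylcyclohex-2-en-1-yl]but-3-en-2-one | CC(=O)/C=C/[C@H]1C(C)=CCCC1(C)C | starting material
17 | (E)-4-[(1R,4R)-4-hydroxy-2,6,6-trimethylcyclohex-2-en-1-yl]but-3-en-2-one | CC(=O)/C=C/[C@H]1C(C)=C[C@H](O)CC1(C)C | intermediate
18 | (E)-4-[(1R,4R)-4-[(tert-butyldimethylsilyl)oxy]-2,6,6-trimethylcyclohex-2-en-1-yl]but-3-en-2-one | CC(=O)/C=C/[C@H]1C(C)=C[C@H](O[Si](C)(C)C(C)(C)C)CC1(C)C | intermediate
19 | diethyl (E)-4-[(1R,4R)-4-[(tert-butyldimethylsilyl)oxy]-2,6,6-trimethylcyclohex-2-en-1-yl]buta-1,3-dien-2-yl phosphate | C=C(OP(=O)(OCC)OCC)/C=C/[C@H]1C(C)=C[C@H](O[Si](C)(C)C(C)(C)C)CC1(C)C | intermediate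
20 | tert-butyl{[(1R,4R)-4-[(E)-but-1-en-3-yn-1-yl]-3,5,5-trimethylcyclohex-2-en-1-yl]oxy}dimethylsilane | C#C/C=C/[C@H]1C(C)=C[C@H](O[Si](C)(C)C(C)(C)C)CC1(C)C | intermediate
21 | [(1E,3E)-4-[(1R,4R)-4-[(tert-butyldimethylsilyl)oxy]-2,6,6-trimethylcyclohex-2-en-1-yl]-2-methylbuta-1,3-dien-1-yl]dimethylalane | C[Al](C)/C=C(C)/C=C/[C@H]1C(C)=C[C@H](O[Si](C)(C)C(C)(C)C)CC1(C)C | intermediate
22 | tert-butyldimethyl{[(1R,4R)-3,5,5-trimethyl-4-[(1E,3E,5E)-3-methyl-8-(trimethylsilyl)octa-1,3,5-trien-7-yn-1-yl]cyclohex-2-en-1-yl]oxy}silane | C[Si](C)(C)C#C/C=C/C=C(C)/C=C/[C@H]1C(C)=C[C@H](O[Si](C)(C)C(C)(C)C)CC1(C)C | intermediate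
23 | tert-butyldimethyl{[(1R,4R)-3,5,5-trimethyl-4-[(1E,3E,5E)-3-methylocta-1,3,5-trien-7-yn-1-yl]cyclohex-2-en-1-yl]oxy}silane | C#C/C=C/C=C(C)/C=C/[C@H]1C(C)=C[C@H](O[Si](C)(C)C(C)(C)C)CC1(C)C | intermediate
24 | [(1E,3E,5E,7E)-8-[(1R,4R)-4-[(tert-butyldimethylsilyl)oxy]-2,6,6-trimethylcyclohex-2-en-1-yl]-2,6-dimethylocta-1,3,5,7-tetraen-1-yl]dimethylalane | C[Al](C)/C=C(C)/C=C/C=C(C)/C=C/[C@H]1C(C)=C[C@H](O[Si](C)(C)C(C)(C)C)CC1(C)C | intermediate
25 | {[(1R,4R)-4-[(1E,3E,5E,7E,9E)-10-bromo-3,7-dimethyldeca-1,3,5,7,9-pentaen-1-yl]-3,5,5-trimethylcyclohex-2-en-1-yl]oxy}(tert-butyl)dimethylsilane | Br/C=C/C=C(C)/C=C/C=C(C)/C=C/[C@H]1C(C)=C[C@H](O[Si](C)(C)C(C)(C)C)CC1(C)C | intermediate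
26 | dimethylaluminium (R)-4-[(1E,3E,5E,7E)-8-(dimethylalumanyl)-3,7-dimethylocta-1,3,5,7-tetraen-1-yl]-3,5,5-trimethylcyclohex-3-en-1-olate | C[Al](C)O[C@@H]1CC(C)=C(/C=C/C(C)=C/C=C/C(C)=C/[Al](C)C)C(C)(C)C1 | intermediate
27 | (3R,3'R,6'R)-3'-[(tert-butyldimethylsilyl)oxy]-β,ε-caroten-3-ol | O[C@@H]1CC(C)=C(/C=C/C(C)=C/C=C/C(C)=C/C=C/C=C(C)/C=C/C=C(C)/C=C/[C@H]2C(C)=C[C@H](O[Si](C)(C)C(C)(C)C)CC2(C)C)C(C)(C)C1 | intermediate
28 | hexadecanoyl chloride | CCCCCCCCCCCCCCCC(=O)Cl | starting material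
29 | (3R,3'R,6'R)-3'-[(tert-butyldimethylsilyl)oxy]-β,ε-caroten-3-yl hexadecanoate | CCCCCCCCCCCCCCCC(=O)O[C@@H]1CC(C)=C(/C=C/C(C)=C/C=C/C(C)=C/C=C/C=C(C)/C=C/C=C(C)/C=C/[C@H]2C(C)=C[C@H](O[Si](C)(C)C(C)(C)C)CC2(C)C)C(C)(C)C1 | intermediate
30 | (3R,3'R,6'R)-3'-hydroxy-β,ε-caroten-3-yl hexadecanoate (lutein 3-O-palmitate) | CCCCCCCCCCCCCCCC(=O)O[C@@H]1CC(C)=C(/C=C/C(C)=C/C=C/C(C)=C/C=C/C=C(C)/C=C/C=C(C)/C=C/[C@H]2C(C)=C[C@H](O)CC2(C)C)C(C)(C)C1 | target

**Count and risks**

Total step count: 17. Longest linear sequence: 9 steps (steps 3–8, then 15–17; the ε branch, steps 9–14 then 15–17, is equally long).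

Steps most likely to fail:

(a) Step 15. The long bromopentaene may be lost by homocoupling or E/Z isomerisation while transmetalation from the aluminium alkoxide-bearing alane is slow. The fallback sets out from 15 and 25 and comes back at 27, using two isolable partners and a Stille coupling. The alane from 15 (Me3Al, Cp2ZrCl2) would be quenched with I2 in THF at −30 °C to give (R)-4-[(1E,3E,5E,7E)-8-iodo-3,7-dimethylocta-1,3,5,7-tetraen-1-yl]-3,5,5-trimethylcyclohex-3-en-1-ol F6. Bromide 25 would be converted with Me3SnSnMe3 and Pd(PPh3)4 into the trimethylstannylpentaene F7. Coupling of F6 with F7 (Pd2(dba)3, AsPh3, NMP, 23 °C, dark) should give 27.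

(b) Step 5. Oxidative addition and alkene insertion at the tetrasubstituted, doubly flanked enol triflate may be too slow, so that triflate hydrolysis or reduction and enone polymerisation take over. The fallback sets out from 8 (with 5) and comes back at 12, bypassing 10. Bromoenyne 5 would be converted by bromine–lithium exchange (t-BuLi, Et2O, −100 °C) and Bu3SnCl into (E)-tributyl[4-(trimethylsilyl)but-1-en-3-yn-1-yl]stannane F1. Stille coupling of 8 with F1 (Pd2(dba)3, AsPh3, NMP, 60 °C) should give the silylated β-ring enyne F2, and K2CO3 in MeOH would remove the alkynyl silyl group to give 12.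

(c) Step 9. The enzymatic hydroxylation may show insufficient regio- or diastereoselectivity, over-oxidation to the 3-ketone, or too low a productivity on scale. The fallback sets out from 16 and comes back at 17 by a chemical oxidation/reduction sequence.
- Ketalisation (ethylene glycol, HC(OEt)3, cat. p-TsOH, 23 °C) would give the α-ionone ethylene ketal F3.
- Allylic oxidation (t-BuOOH, NaOCl, K2CO3, MeCN, 0 °C) would give the 3-oxo ketal F4.
- Reduction with LiBH(s-Bu)3 (THF, −78 °C) should give mainly the 3,6-trans hydroxy ketal F5, the hydride being delivered anti to the pseudo-axial C1 methyl (the cis isomer is separable by chromatography).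
- Mild hydrolysis (PPTS, acetone/H2O, 23 °C) would return 17.

**Further compounds**
F1 | step 5 | (E)-tributyl[4-(trimethylsilyl)but-1-en-3-yn-1-yl]stannane | CCCC[Sn](CCCC)(CCCC)/C=C/C#C[Si](C)(C)C
F2 | step 5 | tert-butyldimethyl{[(R)-3,5,5-trimethyl-4-[(E)-4-(trimethylsilyl)but-1-en-3-yn-1-yl]cyclohex-3-en-1-yl]oxy}silane | CC(C)(C)[Si](C)(C)O[C@@H]1CC(C)=C(/C=C/C#C[Si](C)(C)C)C(C)(C)C1
F3 | step 9 | 2-methyl-2-[(E)-2-[(R)-2,6,6-trimethylcyclohex-2-en-1-yl]ethenyl]-1,3-dioxolane | CC1(/C=C/[C@H]2C(C)=CCCC2(C)C)OCCO1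
F4 | step 9 | (R)-3,5,5-trimethyl-4-[(E)-2-(2-methyl-1,3-dioxolan-2-yl)ethenyl]cyclohex-2-en-1-one | CC1(/C=C/[C@H]2C(C)=CC(=O)CC2(C)C)OCCO1
F5 | step 9 | (1R,4R)-3,5,5-trimethyl-4-[(E)-2-(2-methyl-1,3-dioxolan-2-yl)ethenyl]cyclohex-2-en-1-ol | CC1(/C=C/[C@H]2C(C)=C[C@H](O)CC2(C)C)OCCO1
F6 | step 15 | (R)-4-[(1E,3E,5E,7E)-8-iodo-3,7-dimethylocta-1,3,5,7-tetraen-1-yl]-3,5,5-trimethylcyclohex-3-en-1-ol | O[C@@H]1CC(C)=C(/C=C/C(C)=C/C=C/C(C)=C/I)C(C)(C)C1
F7 | step 15 | tert-butyldimethyl{[(1R,4R)-3,5,5-trimethyl-4-[(1E,3E,5E,7E,9E)-3,7-dimethyl-10-(trimethylstannyl)deca-1,3,5,7,9-pentaen-1-yl]cyclohex-2-en-1-yl]oxy}silane | C[Sn](C)(C)/C=C/C=C(C)/C=C/C=C(C)/C=C/[C@H]1C(C)=C[C@H](O[Si](C)(C)C(C)(C)C)CC1(C)C
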